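The aryl–ethyl ester is trivial. The difficulty is the acyl part, an unbranched, odd-numbered C37 chain (C1 = carbonyl) that is not a catalogue compound. The route rests on cutting this chain at its centre, C19–C20, a bond between two unactivated CH2 groups. A mixed anodic Kolbe coupling forms it in one operation. Nonadecanoic acid and mono-tert-butyl icosanedioate each lose CO2 at platinum, and the octadecyl (C20–C37) and ester-bearing nonadecyl (C1–C19) radicals combine (19 + 20 − 2 = 37). The step exploits the fact that C2–C37 carries no branch or heteroatom, so only primary radicals arise. The oxidisable 4-hydroxyphenyl ring is kept out of the cell and joined afterwards, unprotected, through its primary alcohol.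

Key step: step 1

Remark: the target has no stereocentre and no stereogenic double bond, so there is no enantiomer to select. The acyl chain of the SMILES is read as 37 carbons including the carbonyl carbon (heptatriacontanoyl, CH3(CH2)35CO).

Step 1
Reactants: 1 nonadecanoic acid (commercial, CH3(CH2)17CO2H); 2 20-(tert-butoxy)-20-oxoicosanoic acid (commercial mono-tert-butyl ester of icosanedioic acid, HO2C(CH2)18CO2tBu)
Product: 5 tert-butyl heptatriacontanoate, via octadecyl radical 3 (not isolated), via 19-tert-butoxy-19-oxononadecyl radical 4 (not isolated)
Conditions: undivided cell, smooth Pt anode / Pt cathode, constant current ca. 0.15–0.2 A cm⁻², 1 (1 equiv), 2 (3 equiv), NaOMe (ca. 5 mol % of total acid), MeOH with heptane as co-solvent, 50–55 °C, until the electrolyte turns faintly alkaline, polarity reversed at intervals; SiO2 (warm heptane, then heptane–toluene), then recrystallisation from acetone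
Reagents that add atoms: none
Why: Mixed (crossed) Kolbe electrolysis: at smooth Pt and high current density both carboxylates are oxidised by one electron and lose CO2, leaving the primary radicals 3 and 4 in high local concentration at the anode, where they combine to the C19–C20 bond while the carboxyl protons are reduced to H2 at the cathode. The closest known reaction type is the classical anodic cross-coupling of a fatty acid with a dicarboxylic half-ester for chain extension. No ring is closed and no stereocentre is formed. Radical coupling is favoured over two-electron (Hofer–Moest) oxidation by the substrates, because both radical centres are unbranched primary carbons with no α-heteroatom or α-branch, and this is supported by the weakly acidic medium, the Pt surface and the high current density. Cross- versus homo-coupling is only statistical because 3 and 4 are equally reactive, so the cheap half-ester 2 is used in excess to channel most of 1 into 5, and the three coupling products carry zero, one or two ester groups and should separate on silica, with short-chain disproportionation material removed by the recrystallisation. The tert-butyl ester is inert to methanol and to methoxide formed at the cathode, and no oxidisable arene is present at this stage.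

Step 2
Reactants: 5 tert-butyl heptatriacontanoate
Product: 6 heptatriacontanoic acid
Conditions: TFA–CHCl3 1:2, 40 °C; evaporate; recrystallise from hot toluene
Reagents that add atoms: none
Why: Acid-mediated tert-butyl ester cleavage (AAL1 ionisation to the tert-butyl cation, which loses a proton to isobutene) should be clean because the saturated chain offers no other reactive site and no stereocentre is involved.

Step 3
Reactants: 6 heptatriacontanoic acid; 7 tyrosol (4-(2-hydroxyethyl)phenol, commercial)
Product: 8 2-(4-hydroxyphenyl)ethyl heptatriacontanoate (target CNP0230173.0)
Conditions: 7 (3 equiv), immobilised Candida antarctica lipase B (Novozym 435), 4 Å MS, toluene–2-methyl-2-butanol 3:1, 65–70 °C; hot filtration, aqueous wash to remove excess 7, recrystallisation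
Reagents that add atoms: none
Why: Lipase-catalysed chemoselective esterification: the serine acyl-enzyme formed from 6 is intercepted by the unhindered primary alcohol of 7 while the phenolic OH is not accepted as a nucleophile, the tertiary co-solvent alcohol is not acylated and the sieves remove water to pull the equilibrium, so neither a protecting group nor stereocontrol is needed.

Compound list
1 | nonadecanoic acid | CCCCCCCCCCCCCCCCCCC(=O)O | starting material
2 | 20-(tert-butoxy)-20-oxoicosanoic acid | OC(=O)CCCCCCCCCCCCCCCCCCC(=O)OC(C)(C)C | starting material
3 | octadecyl radical | CCCCCCCCCCCCCCCCC[CH2] | intermediate
4 | 19-tert-butoxy-19-oxononadecyl radical | [CH2]CCCCCCCCCCCCCCCCCC(=O)OC(C)(C)C | intermediate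
5 | tert-butyl heptatriacontanoate | CCCCCCCCCCCCCCCCCCCCCCCCCCCCCCCCCCCCC(=O)OC(C)(C)C | intermediate
6 | heptatriacontanoic acid | CCCCCCCCCCCCCCCCCCCCCCCCCCCCCCCCCCCCC(=O)O | intermediate
7 | tyrosol, 4-(2-hydroxyethyl)phenol | OCCc1ccc(O)cc1 | starting material
8 | 2-(4-hydroxyphenyl)ethyl heptatriacontanoate | CCCCCCCCCCCCCCCCCCCCCCCCCCCCCCCCCCCCC(=O)OCCc1ccc(O)cc1 | target

Total step count: 3. Longest linear sequence: 3 (steps 1–3).

Steps most likely to fail

1. Step 1. Waxy coupling products may coat the anode, which breaks down the carboxylate layer and shifts the reaction towards two-electron oxidation. The radicals may also disproportionate, and the partition between cross- and homo-coupling is purely statistical. The fallback replaces the statistical radical dimerisation by a polarity-differentiated cross-coupling. It sets out from 2 and returns at 5. The free carboxyl group of 2 is converted (N-hydroxyphthalimide, DIC, cat. DMAP, CH2Cl2) into the redox-active ester 1-tert-butyl 20-(1,3-dioxoisoindolin-2-yl) icosanedioate F1. Purchased 1-bromooctadecane F2 is turned with Mg in THF into octadecylmagnesium bromide F3, and this with ZnCl2 (0.5 equiv) into dioctadecylzinc F4. A nickel-catalysed decarboxylative Negishi-type alkyl–alkyl coupling of F1 with F4 (NiCl2·glyme, 4,4'-di-tert-butyl-2,2'-bipyridine, THF–DMF, rt) should form the same C19–C20 bond and give 5. The tert-butyl ester is inert to the organozinc reagent.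

2. Step 3. Acyl-enzyme formation may be slow or absent, because the very long acyl donor is poorly soluble and the solvent needs of the waxy acid and the polar diol differ. The fallback activates the alcohol instead of the acid. It sets out from 6 and 7 and returns at 8. It is a Mitsunobu esterification (PPh3, DIAD, THF–toluene, ca. 45 °C), in which the primary alcohol of 7 becomes the alkoxyphosphonium ion. The carboxylic acid, far more acidic than the phenol, acts as the pronucleophile, so the phenol should stay free. This fallback makes no new compound (F0).

3. Step 2. The substrate may crystallise out of the acidic medium, which leaves the acidolysis incomplete, and the high-melting, sparingly soluble free acid may be lost in handling. The fallback bypasses the free acid and the enzyme. It sets out from 5 and returns at 8. The tert-butyl ester is converted directly with SOCl2 (neat or in toluene, 50–60 °C) into heptatriacontanoyl chloride F5. This acylates 7 (3 equiv) without any base in warm THF–dimethyl carbonate. Under these non-basic conditions the aliphatic OH is the better nucleophile and the phenol should remain unacylated.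

Further compounds
F1 | step 1 | 1-tert-butyl 20-(1,3-dioxoisoindolin-2-yl) icosanedioate | CC(C)(C)OC(=O)CCCCCCCCCCCCCCCCCCC(=O)ON1C(=O)c2ccccc2C1=O
F2 | step 1 | 1-bromooctadecane (purchased) | CCCCCCCCCCCCCCCCCCBr
F3 | step 1 | octadecylmagnesium bromide | CCCCCCCCCCCCCCCCCC[Mg]Br
F4 | step 1 | dioctadecylzinc | CCCCCCCCCCCCCCCCCC[Zn]CCCCCCCCCCCCCCCCCC
F0 | step 3 | none | none
F5 | step 2 | heptatriacontanoyl chloride | CCCCCCCCCCCCCCCCCCCCCCCCCCCCCCCCCCCCC(=O)Cl
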